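**Assumption:** the target is taken exactly as the given SMILES (4R ring carbon, 6R tertiary carbinol, 4E alkene); in step 7 the (S,S)-ligand is written for the (R)-carbinol, and its mirror image is used if the first run shows the opposite sense.

## Retrosynthetic overview

1. 16 ⇒ 11 + 15 by E-selective cross-metathesis of the side-chain CH=CH.
2. 15 ⇒ 12 + 13: Pd-catalysed dynamic kinetic asymmetric C–O bond formation on racemic isoprene monoxide, then O→O acyl shift (key step; sets the carbinol centre and installs the ester).
3. 11 ⇒ 9 (Stille vinylation) ⇒ 7 (ene chlorination of the isopropenyl group).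
4. 7 ⇒ 6 ⇒ 5 ⇒ 3 ⇒ 1: oxidation, acid-catalysed epoxide opening with cyclobutane fragmentation, epoxidation, O-acylation of (−)-myrtenol.
5. Rings: the six-membered ring comes from the pinane core of 1 (cyclobutane cleaved in step 3); the only ring made is the transient oxirane of 5 (step 2), opened in step 3.

## Route

**Step 1**
Reactants: 1 (1R,5S)-(−)-myrtenol; 2 isobutyryl chloride
Product: 3 myrtenyl isobutyrate [(1R,5S)-6,6-dimethylbicyclo[3.1.1]hept-2-en-2-yl]methyl 2-methylpropanoate
Conditions: i-PrCOCl (1.1 equiv), Et3N (1.3 equiv), DMAP (5 mol %), CH2Cl2, 0 °C → rt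
Reagents that add atoms: isobutyryl chloride, CC(C)C(Cl)=O
Why: DMAP-catalysed acylation (nucleophilic acyl substitution) of the primary allylic alcohol; no stereocentre is touched.

**Step 2**
Reactants: 3; 4 hydrogen peroxide (30 % aq.)
Product: 5 2,3-epoxide of 3 (7,7-dimethyl-3-oxatricyclo[4.1.1.0^2,4]octan-2-yl)methyl 2-methylpropanoate with the oxirane oxygen anti to the CMe2 bridge
Conditions: MeReO3 (0.5 mol %), pyridine (12 mol %), 30 % aq. H2O2 (1.5 equiv), CH2Cl2, rt
Reagents that add atoms: hydrogen peroxide, OO
Why: Methyltrioxorhenium-catalysed epoxidation of the only alkene under pyridine-buffered conditions that spare the acid-labile epoxide; the CMe2 bridge blocks one face, so both oxirane carbons are set by attack anti to it, as in α-pinene.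

**Step 3**
Reactants: 5
Product: 6 [(4R,6S)-6-hydroxy-4-(prop-1-en-2-yl)cyclohex-1-en-1-yl]methyl 2-methylpropanoate
Conditions: H3PW12O40 (1 mol %), DMA, 60 °C
Reagents that add atoms: none
Why: Acid-catalysed epoxide isomerisation with cyclobutane fragmentation (the α-pinene oxide → trans-carveol reaction type): the tertiary C–O bond ionises with anti-periplanar C1–C6 cleavage, and the resulting tertiary cation loses a methyl proton to give the isopropenyl group. The secondary C–O bond (6S, trans) and the former bridgehead carbon (now 4R) are not touched, so the ring stereocentre comes directly from 1.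

**Step 4**
Reactants: 6
Product: 7 [(4R)-6-oxo-4-(prop-1-en-2-yl)cyclohex-1-en-1-yl]methyl 2-methylpropanoate
Conditions: Dess–Martin periodinane (1.2 equiv), CH2Cl2, 0 °C → rt
Reagents that add atoms: none
Why: Dess–Martin oxidation of the secondary allylic alcohol to the enone; the 4R centre is β to the new ketone and cannot epimerise.

**Step 5**
Reactants: 7; 8 calcium hypochlorite
Product: 9 [(4R)-4-(3-chloroprop-1-en-2-yl)-6-oxocyclohex-1-en-1-yl]methyl 2-methylpropanoate
Conditions: Ca(OCl)2, CO2 (dry ice), CH2Cl2/H2O, 0 °C
Reagents that add atoms: calcium hypochlorite, [Ca+2].[O-]Cl.[O-]Cl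
Why: Ene-type allylic chlorination by HOCl on the electron-rich 1,1-disubstituted alkene only, since the enone alkene is electron-poor (same selectivity as carvone → 10-chlorocarvone); no stereocentre is involved.

**Step 6**
Reactants: 9; 10 tributyl(vinyl)stannane
Product: 11 [(4R)-6-oxo-4-(penta-1,4-dien-2-yl)cyclohex-1-en-1-yl]methyl 2-methylpropanoate
Conditions: Pd2(dba)3 (2.5 mol %), AsPh3 (10 mol %), Bu3SnCH=CH2 (1.2 equiv), THF, 45 °C
Reagents that add atoms: tributyl(vinyl)stannane, C=C[Sn](CCCC)(CCCC)CCCC
Why: Stille allyl–vinyl coupling: the π-allyl palladium intermediate has two equivalent CH2 termini, so there is no regiochemical issue. Neutral conditions spare the acyloxymethyl enone, and the allylic chloride ionises much faster than the allylic carboxylate with the weakly donating arsine.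

**Step 7**
Reactants: 12 racemic 2-methyl-2-vinyloxirane (isoprene monoxide); 13 isobutyric acid
Product: 15 (2R)-2-hydroxy-2-methylbut-3-en-1-yl 2-methylpropanoate, via tertiary allylic ester 14 (not isolated)
Conditions: Pd2(dba)3·CHCl3 (1 mol %), (S,S)-DACH-naphthyl Trost ligand (3 mol %), i-PrCO2H (1.05 equiv), Cs2CO3 (5 mol %), CH2Cl2, 0 °C → rt; then DMAP (10 mol %), rt
Reagents that add atoms: isobutyric acid, CC(C)C(O)=O
Why: Proposed new method: Pd(0) opens racemic 12 to a π-allyl palladium alkoxide that the acid protonates; the two diastereomeric π-allyl complexes interconvert by η3–η1–η3 slippage at the unsubstituted CH2 terminus faster than they are attacked, and the hydrogen-bonded isobutyrate is delivered inside the chiral ligand pocket to the tertiary terminus next to the hydroxyl, which forms the C–O bond and sets the (R) centre in 14; base-catalysed 1,2 O→O acyl shift through a five-membered orthoester then moves the ester to the primary oxygen without touching the stereocentre, which is downhill and turns the ionisable tertiary allylic ester into a tertiary allylic alcohol that Pd(0) no longer ionises, so the ee is locked and the linear 1,4-adduct is avoided; the closest known reaction type is the Trost Pd-catalysed dynamic kinetic asymmetric allylic substitution (Tsuji–Trost) of isoprene monoxide with alcohols (borane co-catalyst) or phthalimide, together with the racemic Pd(0) addition of carboxylic acids to diene monoepoxides.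

**Step 8**
Reactants: 11; 15
Product: 16 [(4R)-4-[(4E,6R)-6-hydroxy-6-methyl-7-(2-methylpropanoyloxy)hepta-1,4-dien-2-yl]-6-oxocyclohex-1-en-1-yl]methyl 2-methylpropanoate (CNP0536801.1)
Conditions: Hoveyda–Grubbs II (5 mol %), 15 (3 equiv), 1,4-benzoquinone (10 mol %), CH2Cl2, 40 °C
Reagents that add atoms: (2R)-2-hydroxy-2-methylbut-3-en-1-yl 2-methylpropanoate (15), C=C[C@@](C)(O)COC(=O)C(C)C
Why: Olefin cross-metathesis between the terminal vinyl group of 11 and the unprotected tertiary allylic alcohol 15, which is slow to homodimerise and gives the E-alkene under thermodynamic control. The 1,1-disubstituted and enone alkenes are inert to the catalyst, benzoquinone suppresses migration of the skipped diene, and both stereocentres are untouched.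

## Compound list

1 | (1R,5S)-(−)-myrtenol | OCC1=CC[C@H]2C[C@@H]1C2(C)C | starting material
2 | isobutyryl chloride (2-methylpropanoyl chloride) | CC(C)C(Cl)=O | starting material
3 | [(1R,5S)-6,6-dimethylbicyclo[3.1.1]hept-2-en-2-yl]methyl 2-methylpropanoate (myrtenyl isobutyrate) | CC(C)C(=O)OCC1=CC[C@H]2C[C@@H]1C2(C)C | intermediate
4 | hydrogen peroxide (30 % aq.) | OO | starting material
5 | (7,7-dimethyl-3-oxatricyclo[4.1.1.0^2,4]octan-2-yl)methyl 2-methylpropanoate, oxirane O anti to the CMe2 bridge | CC(C)C(=O)OC[C@]13O[C@H]1C[C@H]2C[C@@H]3C2(C)C | intermediate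
6 | [(4R,6S)-6-hydroxy-4-(prop-1-en-2-yl)cyclohex-1-en-1-yl]methyl 2-methylpropanoate | CC(C)C(=O)OCC1=CC[C@@H](C(C)=C)C[C@@H]1O | intermediate
7 | [(4R)-6-oxo-4-(prop-1-en-2-yl)cyclohex-1-en-1-yl]methyl 2-methylpropanoate | CC(C)C(=O)OCC1=CC[C@@H](C(C)=C)CC1=O | intermediate
8 | calcium hypochlorite | [Ca+2].[O-]Cl.[O-]Cl | starting material
9 | [(4R)-4-(3-chloroprop-1-en-2-yl)-6-oxocyclohex-1-en-1-yl]methyl 2-methylpropanoate | CC(C)C(=O)OCC1=CC[C@@H](C(CCl)=C)CC1=O | intermediate
10 | tributyl(vinyl)stannane | C=C[Sn](CCCC)(CCCC)CCCC | starting material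
11 | [(4R)-6-oxo-4-(penta-1,4-dien-2-yl)cyclohex-1-en-1-yl]methyl 2-methylpropanoate | CC(C)C(=O)OCC1=CC[C@@H](C(CC=C)=C)CC1=O | intermediate
12 | racemic 2-methyl-2-vinyloxirane (isoprene monoxide) | C=CC1(C)CO1 | starting material
13 | isobutyric acid (2-methylpropanoic acid) | CC(C)C(O)=O | starting material
14 | (2R)-1-hydroxy-2-methylbut-3-en-2-yl 2-methylpropanoate | C=C[C@@](C)(OC(=O)C(C)C)CO | intermediate
15 | (2R)-2-hydroxy-2-methylbut-3-en-1-yl 2-methylpropanoate | C=C[C@@](C)(O)COC(=O)C(C)C | intermediate
16 | [(4R)-4-[(4E,6R)-6-hydroxy-6-methyl-7-(2-methylpropanoyloxy)hepta-1,4-dien-2-yl]-6-oxocyclohex-1-en-1-yl]methyl 2-methylpropanoate (CNP0536801.1) | C=C(C/C=C/[C@@](C)(O)COC(=O)C(C)C)[C@@H]1CC=C(COC(=O)C(C)C)C(=O)C1 | target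

## Step count and risk

Total step count: 8. Longest linear sequence: 7 (steps 1–6, then 8).

The three steps most likely to fail are 7, 3 and 8.

The new C–O bond-forming reaction of step 7 is the least certain. The carboxylate may attack the CH2 terminus and give the linear 1,4-adduct, or the tertiary ester may re-ionise before the acyl shift and lose ee. The fallback uses known chemistry, sets out from 12 and comes back to the route at 15. The established Trost asymmetric addition of 4-methoxybenzyl alcohol to 12 (Pd2(dba)3·CHCl3, (S,S)-DACH-phenyl ligand, catalytic BEt3, CH2Cl2) gives (2R)-2-[(4-methoxyphenyl)methoxy]-2-methylbut-3-en-1-ol F1. Acylation of its primary hydroxyl with 2 (Et3N, DMAP) gives (2R)-2-[(4-methoxyphenyl)methoxy]-2-methylbut-3-en-1-yl 2-methylpropanoate F2. DDQ in wet CH2Cl2 then removes the PMB group to give 15.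

The fragmentation of step 3 may be unselective under anhydrous acid, giving campholenic-type or hydride-shift products, or a mixture of proton-loss isomers. The fallback sets out from 5 and comes back at 7. It traps the cation with water, as in the α-pinene oxide → trans-sobrerol reaction: 5 in aqueous acetone with a trace of H2SO4 gives [(4R,6S)-6-hydroxy-4-(2-hydroxypropan-2-yl)cyclohex-1-en-1-yl]methyl 2-methylpropanoate F3. Dess–Martin oxidation of the secondary alcohol gives [(4R)-4-(2-hydroxypropan-2-yl)-6-oxocyclohex-1-en-1-yl]methyl 2-methylpropanoate F4. Dehydration of the tertiary alcohol (SOCl2, pyridine, 0 °C) gives 7, and the minor isopropylidene isomer is removed on AgNO3-impregnated silica.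

The cross-metathesis of step 8 may suffer from migration of the skipped diene or from low conversion of the hindered tertiary allylic alcohol. The fallback sets out from 9 and 15 and comes back at 16, bypassing 11. Cross-metathesis of 15 with vinylboronic acid pinacol ester (Hoveyda–Grubbs II, CH2Cl2, 40 °C) gives (2R,3E)-2-hydroxy-2-methyl-4-(4,4,5,5-tetramethyl-1,3,2-dioxaborolan-2-yl)but-3-en-1-yl 2-methylpropanoate F5. A Pd-catalysed allyl–alkenyl Suzuki–Miyaura coupling of this with the allylic chloride 9 (Pd(PPh3)4, CsF, THF, 50 °C) gives 16 directly.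

## Further compounds

F1 | step 7 | (2R)-2-[(4-methoxyphenyl)methoxy]-2-methylbut-3-en-1-ol | C=C[C@@](C)(OCc1ccc(OC)cc1)CO
F2 | step 7 | (2R)-2-[(4-methoxyphenyl)methoxy]-2-methylbut-3-en-1-yl 2-methylpropanoate | C=C[C@@](C)(OCc1ccc(OC)cc1)COC(=O)C(C)C
F3 | step 3 | [(4R,6S)-6-hydroxy-4-(2-hydroxypropan-2-yl)cyclohex-1-en-1-yl]methyl 2-methylpropanoate | CC(C)C(=O)OCC1=CC[C@@H](C(C)(C)O)C[C@@H]1O
F4 | step 3 | [(4R)-4-(2-hydroxypropan-2-yl)-6-oxocyclohex-1-en-1-yl]methyl 2-methylpropanoate | CC(C)C(=O)OCC1=CC[C@@H](C(C)(C)O)CC1=O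
F5 | step 8 | (2R,3E)-2-hydroxy-2-methyl-4-(4,4,5,5-tetramethyl-1,3,2-dioxaborolan-2-yl)but-3-en-1-yl 2-methylpropanoate | CC1(C)OB(/C=C/[C@@](C)(O)COC(=O)C(C)C)OC1(C)C
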